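## Retrosynthetic overview

1. Rings: A is the phloroglucinol ring of the chromanone, C its pyranone ring, B the 3-aryl ring, D the dimethylpyran ring fused to B. The (3S) centre is set in the last-but-one step by catalyst-controlled protonation at C3 of a 4-silyloxy-2H-chromene (the silyl enol ether of the ketone); global desilylation then gives the target.
2. Key disconnection: ring C is cut at C2–C3 and C4–C4a. The forward step is a cationic formal (4+2) annulation of oxa-Povarov type, ending in a Friedel–Crafts closure, between an O-aryl oxocarbenium ion (C4a=C8a–O1=C2, from an aryl pivaloyloxymethyl ether) and an aryl siloxyalkyne (C3≡C4–OSi).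
3. Enabling feature: ring A is a phloroglucinol ring, so C4a lies ortho to O1 and O5 and para to O7, and the two carbons ortho to O1 are equivalent. C2 is an unsubstituted O–CH2 carbon (formaldehyde level) and C4 is an acyl-level carbon next to the aryl-bearing C3, which is what the two carbons of an ynol ether deliver.
4. Siloxyalkyne: Kowalski ynolate from a benzoate whose ring D comes from a propargyl ether Claisen rearrangement and electrocyclization on methyl 3,4-dihydroxybenzoate. Oxocarbenium precursor: phloroglucinol, bis-silylated and alkylated with chloromethyl pivalate.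
5. Order of ring formation: ring B (bought), ring D (step 3), ring A (bought), ring C (step 7).

Key step: step 7

Assumption: the sense of induction of the chiral acid in step 8 cannot be predicted with certainty for this substrate; the catalyst enantiomer that leads to the (3S) ketone is to be assigned by a first test.

## Route

Step 1
Reactants: 1 methyl 3,4-dihydroxybenzoate
Product: 2 methyl 3-hydroxy-4-[(2-methylbut-3-yn-2-yl)oxy]benzoate
Conditions: 3-chloro-3-methylbut-1-yne (1.5 equiv), K2CO3 (1.1 equiv), KI (cat.), acetone, 55 °C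
Reagents that add atoms: 3-chloro-3-methylbut-1-yne, CC(C)(Cl)C#C
Why: Williamson-type O-propargylation in which one equivalent of carbonate deprotonates the more acidic 4-hydroxyl (para to the ester), so the tertiary propargyl chloride should be taken up mainly at O4.

Step 2
Reactants: 2 methyl 3-hydroxy-4-[(2-methylbut-3-yn-2-yl)oxy]benzoate
Product: 3 methyl 4-[(2-methylbut-3-yn-2-yl)oxy]-3-[(triisopropylsilyl)oxy]benzoate
Conditions: TIPSCl, imidazole, DMF, rt to 40 °C
Reagents that add atoms: triisopropylsilyl chloride, CC(C)[Si](Cl)(C(C)C)C(C)C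
Why: Standard silylation of a phenol, which removes the free catechol hydroxyl before the thermal step and gives a group that survives the organolithium chemistry of step 4.

Step 3
Reactants: 3 methyl 4-[(2-methylbut-3-yn-2-yl)oxy]-3-[(triisopropylsilyl)oxy]benzoate
Product: 5 methyl 2,2-dimethyl-8-[(triisopropylsilyl)oxy]-2H-chromene-6-carboxylate, via allenyl phenol 4 (not isolated)
Conditions: PhNEt2, 190 °C
Reagents that add atoms: none
Why: Aromatic propargyl Claisen rearrangement to the only free ortho carbon gives, after enolization, allenyl phenol 4, which should close to the 2,2-dimethyl-2H-chromene by 1,5-hydrogen shift and oxa-6π electrocyclization.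

Step 4
Reactants: 5 methyl 2,2-dimethyl-8-[(triisopropylsilyl)oxy]-2H-chromene-6-carboxylate
Product: 8 ({2,2-dimethyl-8-[(triisopropylsilyl)oxy]-2H-chromen-6-yl}ethynyloxy)triisopropylsilane, via lithium dibromoenolate 6 (not isolated), via lithium ynolate 7 (not isolated)
Conditions: CH2Br2, LiTMP (2.2 equiv), THF, −78 °C; n-BuLi, −78 → 0 °C; TIPSOTf, −78 °C → rt
Reagents that add atoms: dibromomethane, BrCBr; triisopropylsilyl triflate, CC(C)[Si](OS(=O)(=O)C(F)(F)F)(C(C)C)C(C)C
Why: Kowalski ynolate formation, in which dibromomethyllithium adds to the ester, the dibromoketone is deprotonated to enolate 6, bromine–lithium exchange triggers the 1,2-aryl shift to ynolate 7, and the bulky silyl triflate should silylate the ynolate on oxygen.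

Step 5
Reactants: 9 phloroglucinol (benzene-1,3,5-triol)
Product: 10 3,5-bis[(tert-butyldimethylsilyl)oxy]phenol
Conditions: TBSCl (2.0 equiv), imidazole, DMF, 0 °C → rt
Reagents that add atoms: tert-butyldimethylsilyl chloride, CC(C)(C)[Si](C)(C)Cl
Why: Statistical silylation of a threefold-symmetric triol with two equivalents of silyl chloride; the bis-silyl ether should be separable from mono- and tris-silylated material, which can be recycled.

Step 6
Reactants: 10 3,5-bis[(tert-butyldimethylsilyl)oxy]phenol
Product: 11 {3,5-bis[(tert-butyldimethylsilyl)oxy]phenoxy}methyl pivalate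
Conditions: NaH, THF/DMF, 0 °C; chloromethyl pivalate, NaI (cat.), 0 °C → rt
Reagents that add atoms: chloromethyl pivalate, CC(C)(C)C(=O)OCCl
Why: Williamson ether synthesis of the sodium phenoxide with an acyloxymethyl halide (Finkelstein activation by iodide) should give the aryl acyloxymethyl acetal that carries the future C2.

Step 7
Reactants: 11 {3,5-bis[(tert-butyldimethylsilyl)oxy]phenoxy}methyl pivalate; 8 ({2,2-dimethyl-8-[(triisopropylsilyl)oxy]-2H-chromen-6-yl}ethynyloxy)triisopropylsilane
Product: 14 5,7-bis[(tert-butyldimethylsilyl)oxy]-3-{2,2-dimethyl-8-[(triisopropylsilyl)oxy]-2H-chromen-6-yl}-4-[(triisopropylsilyl)oxy]-2H-chromene, via aryloxymethyl oxocarbenium triflate 12 (not isolated), via silyl ketenium triflate 13 (not isolated)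
Conditions: 8 (1.3 equiv), 2,6-di-tert-butyl-4-methylpyridine (1.5 equiv), TMSOTf (1.2 equiv), CH2Cl2, −78 °C, slow addition of 11, then → −40 °C
Reagents that add atoms: none
Why: Proposed new method: TMSOTf should ionize the pivaloyloxymethyl ether 11 to the O-aryl oxocarbenium ion 12 (a 2-oxoniadiene, C4a=C8a–O1=C2), whose CH2 carbon is attacked by the aryl-bearing carbon of siloxyalkyne 8 (C2–C3 bond) to give silyl ketenium ion 13, and the ortho carbon of ring A then attacks the digonal ketenium carbon (C4–C4a bond) before the hindered pyridine removes the proton of the arenium ion. The closest known reaction types are the oxa-Povarov reaction of O-aryl oxocarbenium ions with alkenes, the addition of siloxyalkynes to oxocarbenium ions generated from acetals, and the cyclization of silyl ketenium ions onto tethered arenes; their union with a formaldehyde-level oxocarbenium ion and an ynol silyl ether as the two-atom partner is the new part. Ring C closes by electrophilic aromatic substitution in a six-membered closure on the digonal carbon (exo with respect to the C4–O bond, the new C3=C4 enol double bond lying inside the ring), with the geometry of the 6-endo-dig closure of aryl propargyl ethers to 2H-chromenes. No stereocenter is formed, because C3 leaves the step as the sp2 carbon of the silyl enol ether and is set in step 8. The step needs the alkyne to outrun ring A of a second molecule and the ring D double bond in capturing the oxocarbenium ion (secured by the far higher nucleophilicity of the unhindered ynol ether carbon, its excess, slow addition of 11 and the damping silyloxy groups on ring A), and it needs C-attack rather than O-attack on the ketenium (secured by C4a being ortho to O1 and O5 and para to O7, against a four-membered closure by the weakly basic ether oxygen O1). There is no regiochemical choice because the two carbons ortho to O1 are equivalent, and the pyridine base keeps triflic acid from protonating 8 or the product enol ether.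

Step 8
Reactants: 14 5,7-bis[(tert-butyldimethylsilyl)oxy]-3-{2,2-dimethyl-8-[(triisopropylsilyl)oxy]-2H-chromen-6-yl}-4-[(triisopropylsilyl)oxy]-2H-chromene
Product: 15 (3S)-5,7-bis[(tert-butyldimethylsilyl)oxy]-3-{2,2-dimethyl-8-[(triisopropylsilyl)oxy]-2H-chromen-6-yl}-2,3-dihydro-4H-chromen-4-one
Conditions: 3,3'-bis(2,4,6-triisopropylphenyl)-BINOL N-triflyl thiophosphoramide (10 mol%, the enantiomer that furnishes 15), MeOH (1.5 equiv), toluene, −20 °C
Reagents that add atoms: none
Why: Catalytic enantioselective protonation of the silyl enol ether of an α-aryl cyclic ketone, in which the chiral Brønsted acid delivers the proton to one face of C3 within a chiral ion pair and methanol takes up the silyl group and regenerates the acid, so the C3 configuration is set by the catalyst.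

Step 9
Reactants: 15 (3S)-5,7-bis[(tert-butyldimethylsilyl)oxy]-3-{2,2-dimethyl-8-[(triisopropylsilyl)oxy]-2H-chromen-6-yl}-2,3-dihydro-4H-chromen-4-one
Product: 16 (3S)-5,7-dihydroxy-3-(8-hydroxy-2,2-dimethyl-2H-chromen-6-yl)-2,3-dihydro-4H-chromen-4-one
Conditions: HF·pyridine, pyridine, THF, 0 °C → rt
Reagents that add atoms: none
Why: Fluoride-mediated cleavage of the three aryl silyl ethers under buffered, weakly acidic conditions, which should neither enolize the C3 stereocenter nor touch the ring D double bond.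

## Compound list

1 | methyl 3,4-dihydroxybenzoate | COC(=O)c1ccc(O)c(O)c1 | starting material
2 | methyl 3-hydroxy-4-[(2-methylbut-3-yn-2-yl)oxy]benzoate | COC(=O)c1ccc(OC(C)(C)C#C)c(O)c1 | intermediate
3 | methyl 4-[(2-methylbut-3-yn-2-yl)oxy]-3-[(triisopropylsilyl)oxy]benzoate | COC(=O)c1ccc(OC(C)(C)C#C)c(O[Si](C(C)C)(C(C)C)C(C)C)c1 | intermediate
4 | methyl 4-hydroxy-3-(3-methylbuta-1,2-dien-1-yl)-5-[(triisopropylsilyl)oxy]benzoate (allenyl phenol, not isolated) | COC(=O)c1cc(C=C=C(C)C)c(O)c(O[Si](C(C)C)(C(C)C)C(C)C)c1 | intermediate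
5 | methyl 2,2-dimethyl-8-[(triisopropylsilyl)oxy]-2H-chromene-6-carboxylate | COC(=O)c1cc(O[Si](C(C)C)(C(C)C)C(C)C)c2OC(C)(C)C=Cc2c1 | intermediate
6 | lithium 2,2-dibromo-1-{2,2-dimethyl-8-[(triisopropylsilyl)oxy]-2H-chromen-6-yl}ethen-1-olate (not isolated) | [Li]OC(=C(Br)Br)c1cc(O[Si](C(C)C)(C(C)C)C(C)C)c2OC(C)(C)C=Cc2c1 | intermediate
7 | lithium 2-{2,2-dimethyl-8-[(triisopropylsilyl)oxy]-2H-chromen-6-yl}ethyn-1-olate (not isolated) | [Li]OC#Cc1cc(O[Si](C(C)C)(C(C)C)C(C)C)c2OC(C)(C)C=Cc2c1 | intermediate
8 | ({2,2-dimethyl-8-[(triisopropylsilyl)oxy]-2H-chromen-6-yl}ethynyloxy)triisopropylsilane | CC(C)[Si](OC#Cc1cc(O[Si](C(C)C)(C(C)C)C(C)C)c2OC(C)(C)C=Cc2c1)(C(C)C)C(C)C | intermediate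
9 | phloroglucinol (benzene-1,3,5-triol) | Oc1cc(O)cc(O)c1 | starting material
10 | 3,5-bis[(tert-butyldimethylsilyl)oxy]phenol | CC(C)(C)[Si](C)(C)Oc1cc(O)cc(O[Si](C)(C)C(C)(C)C)c1 | intermediate
11 | {3,5-bis[(tert-butyldimethylsilyl)oxy]phenoxy}methyl pivalate | CC(C)(C)C(=O)OCOc1cc(O[Si](C)(C)C(C)(C)C)cc(O[Si](C)(C)C(C)(C)C)c1 | intermediate
12 | {3,5-bis[(tert-butyldimethylsilyl)oxy]phenyl}(methylidene)oxonium triflate (O-aryl oxocarbenium ion pair, not isolated) | C=[O+]c1cc(O[Si](C)(C)C(C)(C)C)cc(O[Si](C)(C)C(C)(C)C)c1.[O-]S(=O)(=O)C(F)(F)F | intermediate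
13 | O-triisopropylsilyl ketenium triflate bearing the chromenyl group and the 3,5-bis(silyloxy)phenoxymethyl group on the terminal carbon (not isolated) | CC(C)[Si]([O+]=C=C(COc1cc(O[Si](C)(C)C(C)(C)C)cc(O[Si](C)(C)C(C)(C)C)c1)c1cc(O[Si](C(C)C)(C(C)C)C(C)C)c2OC(C)(C)C=Cc2c1)(C(C)C)C(C)C.[O-]S(=O)(=O)C(F)(F)F | intermediate
14 | 5,7-bis[(tert-butyldimethylsilyl)oxy]-3-{2,2-dimethyl-8-[(triisopropylsilyl)oxy]-2H-chromen-6-yl}-4-[(triisopropylsilyl)oxy]-2H-chromene | CC1(C)C=Cc2cc(C3=C(O[Si](C(C)C)(C(C)C)C(C)C)c4c(O[Si](C)(C)C(C)(C)C)cc(O[Si](C)(C)C(C)(C)C)cc4OC3)cc(O[Si](C(C)C)(C(C)C)C(C)C)c2O1 | intermediate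
15 | (3S)-5,7-bis[(tert-butyldimethylsilyl)oxy]-3-{2,2-dimethyl-8-[(triisopropylsilyl)oxy]-2H-chromen-6-yl}-2,3-dihydro-4H-chromen-4-one | CC1(C)C=Cc2cc([C@H]3COc4cc(O[Si](C)(C)C(C)(C)C)cc(O[Si](C)(C)C(C)(C)C)c4C3=O)cc(O[Si](C(C)C)(C(C)C)C(C)C)c2O1 | intermediate
16 | (3S)-5,7-dihydroxy-3-(8-hydroxy-2,2-dimethyl-2H-chromen-6-yl)-2,3-dihydro-4H-chromen-4-one | CC1(C)C=Cc2cc([C@H]3COc4cc(O)cc(O)c4C3=O)cc(O)c2O1 | target

## Step count and risks

Total step count: 9. Longest linear sequence: 7 steps (steps 1–4 and 7–9, from methyl 3,4-dihydroxybenzoate); the ring A branch (steps 5 and 6) joins at step 7.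

Steps most likely to fail:

1. Step 7 (proposed new method). What may go wrong: Friedel–Crafts oligomerization of ring A by the oxocarbenium ion, protonation of the siloxyalkyne by adventitious acid, or capture of the ketenium ion by triflate, pivalate or O1 before ring closure. The fallback uses known reaction types only and sets out from 5 and 11.
   - Kowalski homologation of 5 (ynolate 7 quenched with dilute aqueous acid) should give {2,2-dimethyl-8-[(triisopropylsilyl)oxy]-2H-chromen-6-yl}acetic acid F1.
   - LiN(SiMe3)2 (2.2 equiv) and Me3SiCl in THF at −78 °C should convert it into the bis(trimethylsilyl) ketene acetal F2.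
   - A Mukaiyama-type alkoxymethylation of F2 with 11 (TMSOTf cat., CH2Cl2, −78 °C, aqueous work-up) should form the C2–C3 bond and give the racemic 3-aryloxy-2-arylpropanoic acid F3.
   - Intramolecular Friedel–Crafts acylation through the mixed anhydride (TFAA, CH2Cl2, 0 °C) should form the C4–C4a bond and give the racemic protected ketone F4.
   - Enol silylation (TIPSOTf, Et3N, CH2Cl2) brings the material back to the route at 14.

2. Step 8. What may go wrong: poor facial selectivity in the proton transfer to the crowded tetrasubstituted enol ether, slow silyl transfer from the hindered triisopropylsilyl group, or acid-mediated enolization of the product. The fallback sets out from 14.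
   - Hydrolysis (1 M HCl, THF, 0 °C) should give the racemic protected ketone F4 (the compound already described under the first fallback).
   - Transfer hydrogenation with dynamic kinetic resolution (RuCl(p-cymene)[(S,S)-TsDPEN], HCO2H/Et3N, EtOAc, 40 °C), in which triethylamine keeps the ketone racemizing and the catalyst reduces one enantiomer, should give the cis alcohol (3S,4S)-5,7-bis[(tert-butyldimethylsilyl)oxy]-3-{2,2-dimethyl-8-[(triisopropylsilyl)oxy]-2H-chromen-6-yl}chroman-4-ol F5.
   - Oxidation with Dess–Martin periodinane (CH2Cl2, 0 °C) should then return the (3S) ketone without touching C3, coming back to the route at 15.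

3. Step 4. What may go wrong: incomplete aryl migration in the carbenoid rearrangement, C-silylation instead of O-silylation of the ynolate, or attack of the alkyllithium on the aryl silyl ether. The fallback sets out from 5.
   - Reduction (i-Bu2AlH, CH2Cl2, −78 °C) should give the benzylic alcohol {2,2-dimethyl-8-[(triisopropylsilyl)oxy]-2H-chromen-6-yl}methanol F6.
   - MnO2 in CH2Cl2 should give the aldehyde F7.
   - Corey–Fuchs olefination (CBr4, PPh3, CH2Cl2, 0 °C) should give the 1,1-dibromoalkene F8.
   - n-BuLi (2.1 equiv, THF, −78 °C) should give the lithium acetylide F9, which is not isolated.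
   - Oxidation of F9 with LiOOt-Bu (from t-BuOOH and LiN(SiMe3)2) gives ynolate 7; silylation with TIPSOTf brings the material back to the route at 8.

## Further compounds

F1 | step 7 | {2,2-dimethyl-8-[(triisopropylsilyl)oxy]-2H-chromen-6-yl}acetic acid | OC(=O)Cc1cc(O[Si](C(C)C)(C(C)C)C(C)C)c2OC(C)(C)C=Cc2c1
F2 | step 7 | bis(trimethylsilyl) ketene acetal of F1, 6-{2,2-bis[(trimethylsilyl)oxy]ethenyl}-2,2-dimethyl-8-[(triisopropylsilyl)oxy]-2H-chromene | C[Si](C)(C)OC(O[Si](C)(C)C)=Cc1cc(O[Si](C(C)C)(C(C)C)C(C)C)c2OC(C)(C)C=Cc2c1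
F3 | step 7 | racemic 3-{3,5-bis[(tert-butyldimethylsilyl)oxy]phenoxy}-2-{2,2-dimethyl-8-[(triisopropylsilyl)oxy]-2H-chromen-6-yl}propanoic acid | OC(=O)C(COc1cc(O[Si](C)(C)C(C)(C)C)cc(O[Si](C)(C)C(C)(C)C)c1)c1cc(O[Si](C(C)C)(C(C)C)C(C)C)c2OC(C)(C)C=Cc2c1
F4 | step 7 | racemic 5,7-bis[(tert-butyldimethylsilyl)oxy]-3-{2,2-dimethyl-8-[(triisopropylsilyl)oxy]-2H-chromen-6-yl}-2,3-dihydro-4H-chromen-4-one | CC1(C)C=Cc2cc(C3COc4cc(O[Si](C)(C)C(C)(C)C)cc(O[Si](C)(C)C(C)(C)C)c4C3=O)cc(O[Si](C(C)C)(C(C)C)C(C)C)c2O1
F5 | step 8 | (3S,4S)-5,7-bis[(tert-butyldimethylsilyl)oxy]-3-{2,2-dimethyl-8-[(triisopropylsilyl)oxy]-2H-chromen-6-yl}chroman-4-ol (cis) | CC1(C)C=Cc2cc([C@H]3COc4cc(O[Si](C)(C)C(C)(C)C)cc(O[Si](C)(C)C(C)(C)C)c4[C@H]3O)cc(O[Si](C(C)C)(C(C)C)C(C)C)c2O1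
F6 | step 4 | {2,2-dimethyl-8-[(triisopropylsilyl)oxy]-2H-chromen-6-yl}methanol | OCc1cc(O[Si](C(C)C)(C(C)C)C(C)C)c2OC(C)(C)C=Cc2c1
F7 | step 4 | 2,2-dimethyl-8-[(triisopropylsilyl)oxy]-2H-chromene-6-carbaldehyde | O=Cc1cc(O[Si](C(C)C)(C(C)C)C(C)C)c2OC(C)(C)C=Cc2c1
F8 | step 4 | 6-(2,2-dibromoethenyl)-2,2-dimethyl-8-[(triisopropylsilyl)oxy]-2H-chromene | BrC(Br)=Cc1cc(O[Si](C(C)C)(C(C)C)C(C)C)c2OC(C)(C)C=Cc2c1
F9 | step 4 | lithium {2,2-dimethyl-8-[(triisopropylsilyl)oxy]-2H-chromen-6-yl}acetylide (not isolated) | [Li]C#Cc1cc(O[Si](C(C)C)(C(C)C)C(C)C)c2OC(C)(C)C=Cc2c1
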